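## Retrosynthetic overview
1. Kurarinone comes from its 2',4'-di-O-MOM ether by acid cleavage of the two MOM groups.
2. Rings A and C form in one flask from a monocyclic 3-cinnamoyl-4-methoxy-6-alkyl-2-pyrone. Base opens the lactone to a dienylketene, 6π closure (C8–C8a) gives ring A, and a catalyst-controlled oxa-Michael addition (O1–C2) gives ring C and the 2S centre.
3. The pyrone comes from O-methylation, alkylation of the 6-methyl dianion with (S)-lavandulyl iodide, and aldol condensation of dehydroacetic acid with 2,4-bis(MOMO)benzaldehyde.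
4. The iodide comes from Evans deconjugative α-prenylation of a senecioyl imide (sets the side-chain centre), then reduction and iodination.
5. Ring order: B is bought, the bought pyrone ring is sacrificed, and A then C form last in the same operation.

Assumption: the quinidine-derived (9R) thiourea is taken to give 2S by analogy with related cinchona-thiourea oxa-Michael cyclisations. If the sense proves opposite, the quinine-derived pseudoenantiomer replaces it.

Stereo note: the side-chain centre of the target matches (S)-lavandulol in space. Its descriptor is S in 7–9, 15 and 16, and becomes R in 20–22 only because CH2–aryl changes the CIP ranking.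

## Route

Step 1
Reactants: 1 (S)-4-benzyl-1,3-oxazolidin-2-one; 2 3-methylbut-2-enoyl chloride
Product: 4 (S)-4-benzyl-3-(3-methylbut-2-enoyl)oxazolidin-2-one, via lithium oxazolidinide 3 (not isolated)
Conditions: n-BuLi (1.0 equiv), THF, −78 °C; then 2, −78 → 0 °C
Reagents that add atoms: none
Why: N-acylation of the lithiated Evans auxiliary by an acid chloride is fast at low temperature and leaves the conjugated alkene and the C4 centre untouched (Evans imide formation).

Step 2
Reactants: 4 (S)-4-benzyl-3-(3-methylbut-2-enoyl)oxazolidin-2-one; 5 1-bromo-3-methylbut-2-ene (prenyl bromide)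
Product: 7 (4S)-4-benzyl-3-[(2S)-5-methyl-2-(prop-1-en-2-yl)hex-4-enoyl]oxazolidin-2-one, via sodium Z-dienolate 6 (not isolated)
Conditions: NaHMDS (1.1 equiv), THF, −78 °C; then 5, −78 → −40 °C
Reagents that add atoms: none
Why: γ-deprotonation of the s-cis imide gives the chelated Z-dienolate, which reacts at Cα on the face opposite the benzyl group (deconjugative Evans alkylation) and so sets the (2S) centre that becomes C2'' of the target.

Step 3
Reactants: 7 (4S)-4-benzyl-3-[(2S)-5-methyl-2-(prop-1-en-2-yl)hex-4-enoyl]oxazolidin-2-one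
Product: 8 (S)-lavandulol, (2S)-5-methyl-2-(prop-1-en-2-yl)hex-4-en-1-ol
Conditions: LiBH4, H2O (1 equiv), Et2O, 0 °C
Reagents that add atoms: none
Why: reductive removal of the auxiliary with LiBH4/H2O attacks the exocyclic carbonyl under nearly non-basic conditions, so the β,γ-unsaturated α-centre neither epimerises nor reconjugates and the alkenes are inert.

Step 4
Reactants: 8 (S)-lavandulol
Product: 9 (S)-lavandulyl iodide, (3S)-3-(iodomethyl)-2,6-dimethylhepta-1,5-diene
Conditions: I2, PPh3, imidazole, CH2Cl2, 0 °C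
Reagents that add atoms: iodine, II
Why: the Appel-type iodination displaces the primary alkoxyphosphonium by SN2 at CH2, so the adjacent stereocentre and both alkenes are not involved.

Step 5
Reactants: 10 2,4-dihydroxybenzaldehyde
Product: 11 2,4-bis(methoxymethoxy)benzaldehyde
Conditions: MOMCl (2.6 equiv), DIPEA (3 equiv), CH2Cl2, 0 °C → reflux
Reagents that add atoms: chloromethyl methyl ether, COCCl
Why: standard phenol acetalisation gives MOM ethers that tolerate amine, LDA, K2CO3 and KHMDS and come off later with mild acid.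

Step 6
Reactants: 11 2,4-bis(methoxymethoxy)benzaldehyde; 12 dehydroacetic acid (3-acetyl-4-hydroxy-6-methyl-2H-pyran-2-one)
Product: 13 3-{(2E)-3-[2,4-bis(methoxymethoxy)phenyl]prop-2-enoyl}-4-hydroxy-6-methyl-2H-pyran-2-one
Conditions: piperidine (0.2 equiv), pyridine (0.2 equiv), CHCl3, reflux, 4 Å MS
Reagents that add atoms: none
Why: under amine catalysis the acetyl CH3 of the chelated tricarbonyl condenses with aryl aldehydes in preference to the 6-methyl group (Claisen–Schmidt/Knoevenagel condensation of dehydroacetic acid) and gives the E-enone.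

Step 7
Reactants: 13 3-{(2E)-3-[2,4-bis(methoxymethoxy)phenyl]prop-2-enoyl}-4-hydroxy-6-methyl-2H-pyran-2-one; 9 (S)-lavandulyl iodide
Product: 15 3-{(2E)-3-[2,4-bis(methoxymethoxy)phenyl]prop-2-enoyl}-4-hydroxy-6-[(3S)-6-methyl-3-(prop-1-en-2-yl)hept-5-en-1-yl]-2H-pyran-2-one, via dilithium dianion 14 (not isolated)
Conditions: LDA (2.3 equiv), THF/DMPU 5:1, −78 °C; then 9, −78 → 0 °C; 1 M HCl to pH 3, 0 °C
Reagents that add atoms: none
Why: the first equivalent of base forms the tricarbonyl enolate, which also deactivates the enone, the second removes a 6-CH3 proton, and the dianion is alkylated at this last-formed, most basic carbon (Hauser-type dianion alkylation, as for triacetic acid lactone) by SN2 at the iodide CH2 without touching the stereocentre.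

Step 8
Reactants: 15 3-{(2E)-3-[2,4-bis(methoxymethoxy)phenyl]prop-2-enoyl}-4-hydroxy-6-[(3S)-6-methyl-3-(prop-1-en-2-yl)hept-5-en-1-yl]-2H-pyran-2-one
Product: 16 3-{(2E)-3-[2,4-bis(methoxymethoxy)phenyl]prop-2-enoyl}-4-methoxy-6-[(3S)-6-methyl-3-(prop-1-en-2-yl)hept-5-en-1-yl]-2H-pyran-2-one
Conditions: Me2SO4 (1.2 equiv), K2CO3 (1.5 equiv), acetone, rt
Reagents that add atoms: dimethyl sulfate, COS(=O)(=O)OC
Why: the acidic 4-OH (pKa about 5) is the only ionisable site, and Me2SO4/K2CO3 O-methylates 4-hydroxy-2-pyrones at O-4, which places the future C5-OMe before ring A exists (O-alkylation of a vinylogous acid).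

Step 9
Reactants: 16 3-{(2E)-3-[2,4-bis(methoxymethoxy)phenyl]prop-2-enoyl}-4-methoxy-6-[(3S)-6-methyl-3-(prop-1-en-2-yl)hept-5-en-1-yl]-2H-pyran-2-one
Product: 21 (2S)-2-[2,4-bis(methoxymethoxy)phenyl]-7-hydroxy-5-methoxy-8-[(2R)-5-methyl-2-(prop-1-en-2-yl)hex-4-en-1-yl]-2,3-dihydro-4H-chromen-4-one, via potassium trienolate 17 (not isolated), via dienylketene enolate 18 (not isolated), via dipotassium chalconate 19 (not isolated), via di-O-MOM-kuraridin 20 (not isolated)
Conditions: KHMDS (2.3 equiv), THF (0.02 M), −78 → 45 °C; AcOH (2.3 equiv), −20 °C; solvent switch to PhMe; quinidine-derived 3,5-(CF3)2C6H3-thiourea (15 mol %), 0 °C → rt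
Reagents that add atoms: none
Why: Proposed new method: KHMDS removes the vinylogous 6-CH2 proton to give 17, whose lactone C–O bond is expelled E1cB-style to the (Z)-dienylketene 18 (the intermediate type that closes in Danheiser and Dötz benzannulations), and 6π-electrocyclisation C8–C8a followed by tautomerisation driven by the second equivalent of base builds ring A as 19 with acyl, OMe, H, O, lavandulyl and O already in the kuraridin pattern, the closest known reactions being the alkoxide-induced isomerisation of 4-methoxy-6-methyl-2-pyrone to phloroglucinol monomethyl ether and the Mg(OMe)2 Claisen cyclisations of polyketide pyrones; after neutralisation to 20 the only ortho OH (C5 is blocked as OMe) adds to the enone in a bifunctional cinchona-thiourea intramolecular oxa-Michael reaction (thiourea binds C=O, quinuclidine activates the phenol), which closes ring C and sets C2 as S under catalyst control, kinetically safe because 6'-methoxychalcones lie far on the flavanone side, while the remote side-chain centre is untouched.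

Step 10
Reactants: 21 (2S)-2-[2,4-bis(methoxymethoxy)phenyl]-7-hydroxy-5-methoxy-8-[(2R)-5-methyl-2-(prop-1-en-2-yl)hex-4-en-1-yl]-2,3-dihydro-4H-chromen-4-one
Product: 22 kurarinone, (2S)-2-(2,4-dihydroxyphenyl)-7-hydroxy-5-methoxy-8-[(2R)-5-methyl-2-(prop-1-en-2-yl)hex-4-en-1-yl]-2,3-dihydro-4H-chromen-4-one
Conditions: 3 M aq HCl, MeOH, 40 °C
Reagents that add atoms: none
Why: acid transacetalisation cleaves aryl MOM ethers under conditions that prenyl-type side chains next to free phenols are known to survive, and avoiding base prevents the phenoxide-assisted ring opening that would scramble C2.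

## Compound list
1 | (S)-4-benzyl-1,3-oxazolidin-2-one | O=C1N[C@@H](Cc2ccccc2)CO1 | starting material
2 | 3-methylbut-2-enoyl chloride | CC(C)=CC(=O)Cl | starting material
3 | lithium (S)-4-benzyl-2-oxooxazolidin-3-ide | [Li+].O=C1[N-][C@@H](Cc2ccccc2)CO1 | intermediate
4 | (S)-4-benzyl-3-(3-methylbut-2-enoyl)oxazolidin-2-one | CC(C)=CC(=O)N1[C@@H](Cc2ccccc2)COC1=O | intermediate
5 | 1-bromo-3-methylbut-2-ene | CC(C)=CCBr | starting material
6 | sodium (Z)-dienolate of 4 | [Na+].C=C(C)/C=C(\[O-])N1[C@@H](Cc2ccccc2)COC1=O | intermediate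
7 | (4S)-4-benzyl-3-[(2S)-5-methyl-2-(prop-1-en-2-yl)hex-4-enoyl]oxazolidin-2-one | C=C(C)[C@H](CC=C(C)C)C(=O)N1[C@@H](Cc2ccccc2)COC1=O | intermediate
8 | (S)-lavandulol | C=C(C)[C@H](CC=C(C)C)CO | intermediate
9 | (S)-lavandulyl iodide, (3S)-3-(iodomethyl)-2,6-dimethylhepta-1,5-diene | C=C(C)[C@H](CC=C(C)C)CI | intermediate
10 | 2,4-dihydroxybenzaldehyde | O=Cc1ccc(O)cc1O | starting material
11 | 2,4-bis(methoxymethoxy)benzaldehyde | O=Cc1ccc(OCOC)cc1OCOC | intermediate
12 | dehydroacetic acid | CC(=O)C1=C(O)C=C(C)OC1=O | starting material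
13 | 3-{(2E)-3-[2,4-bis(methoxymethoxy)phenyl]prop-2-enoyl}-4-hydroxy-6-methyl-2H-pyran-2-one | CC1=CC(O)=C(C(=O)/C=C/c2ccc(OCOC)cc2OCOC)C(=O)O1 | intermediate
14 | dilithium dianion of 13 (4-oxide and 6-methylene enolate) | [Li+].[Li+].C=C1C=C([O-])C(C(=O)/C=C/c2ccc(OCOC)cc2OCOC)=C([O-])O1 | intermediate
15 | 4-hydroxy-6-[(3S)-6-methyl-3-(prop-1-en-2-yl)hept-5-en-1-yl] analogue of 13 | C=C(C)[C@H](CC=C(C)C)CCC1=CC(O)=C(C(=O)/C=C/c2ccc(OCOC)cc2OCOC)C(=O)O1 | intermediate
16 | 4-methyl ether of 15 | C=C(C)[C@H](CC=C(C)C)CCC1=CC(OC)=C(C(=O)/C=C/c2ccc(OCOC)cc2OCOC)C(=O)O1 | intermediate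
17 | potassium trienolate of 16 (6-alkylidene-pyran-2-olate, side-chain centre unchanged) | [K+].C=C(C)[C@H](CC=C(C)C)CC=C1C=C(OC)C(C(=O)/C=C/c2ccc(OCOC)cc2OCOC)=C([O-])O1 | intermediate
18 | ring-opened (Z)-dienylketene potassium enolate | [K+].C=C(C)[C@H](CC=C(C)C)CC=C([O-])/C=C(OC)\C(=C=O)C(=O)/C=C/c1ccc(OCOC)cc1OCOC | intermediate
19 | dipotassium 2',4'-bis-phenolate of 20 | [K+].[K+].C=C(C)[C@H](CC=C(C)C)Cc1c([O-])cc(OC)c(C(=O)/C=C/c2ccc(OCOC)cc2OCOC)c1[O-] | intermediate
20 | 2,4-di-O-MOM-kuraridin, (E)-3-[2,4-bis(methoxymethoxy)phenyl]-1-{2,4-dihydroxy-6-methoxy-3-[(2R)-5-methyl-2-(prop-1-en-2-yl)hex-4-en-1-yl]phenyl}prop-2-en-1-one | C=C(C)[C@H](CC=C(C)C)Cc1c(O)cc(OC)c(C(=O)/C=C/c2ccc(OCOC)cc2OCOC)c1O | intermediate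
21 | 2',4'-di-O-MOM-kurarinone (2S,2''R) | C=C(C)[C@H](CC=C(C)C)Cc1c(O)cc(OC)c2c1O[C@H](c1ccc(OCOC)cc1OCOC)CC2=O | intermediate
22 | kurarinone (2S,2''R) | C=C(C)[C@H](CC=C(C)C)Cc1c(O)cc(OC)c2c1O[C@H](c1ccc(O)cc1O)CC2=O | target

## Step count and risks
Total steps: 10. Longest linear sequence: 8 (steps 1–4 and 7–10). Steps 5–6 form the side branch.

**Step 9.** The ketene/6π ring transformation may stall or give oligomers, and the selectivity at C2 may be modest because of the free 7-OH and the ortho-substituted B ring. The fallback sets out from 16 and comes back at 21.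
- NaOMe (1.1 equiv) in MeOH at 0 °C opens the lactone nucleophilically to the acyclic keto ester F1.
- Mg(OMe)2 in refluxing MeOH then closes ring A by a chelation-directed Claisen (Dieckmann) condensation of the C6 methylene onto the ester, giving 20, which is now isolated.
- NaOAc in warm EtOH closes ring C without stereocontrol, giving 21 together with the C2 epimer F2.
- Transfer hydrogenation with RuCl[(R,R)-TsDPEN](p-cymene) and HCO2H/Et3N in EtOAc selectively reduces the 2R series to the cis-flavan-4-ol F3. Chromatography then leaves 21 (kinetic resolution instead of asymmetric cyclisation).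

**Step 7.** The dianion of the enone-bearing pyrone may add to itself, rearrange on warming, or react too slowly with a β-branched iodide. The fallback sets out from 12 and 9 and comes back at 15.
- 12 is deacetylated (90 % H2SO4, 130 °C) to triacetic acid lactone F4.
- The well-behaved dianion of F4 (LDA, 2.2 equiv, THF/DMPU) is alkylated with 9 to give the 6-alkyl lactone F5.
- AcOH, DCC and DMAP (O-acylation followed by a Fries-type shift to C3) give the 3-acetyl pyrone F6.
- Piperidine-catalysed condensation of F6 with 11 gives 15.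

**Step 8.** Electrophilic methylation may be sluggish on the chelated enol, or may hit O-2 or the acyl oxygen. The fallback sets out from 15 and comes back at 16, and it reverses the polarity of the step.
- TsCl and Et3N in CH2Cl2 at 0 °C give the pyron-4-yl tosylate F7.
- NaOMe (1.0 equiv) in MeOH/THF at −20 °C displaces the tosylate by addition–elimination at the doubly activated C4.

## Further compounds
F1 | step 9 | methyl (8S)-2-{(2E)-3-[2,4-bis(methoxymethoxy)phenyl]prop-2-enoyl}-3-methoxy-11-methyl-5-oxo-8-(prop-1-en-2-yl)dodeca-2,10-dienoate (push–pull C2=C3 alkene, configurationally labile) | C=C(C)[C@H](CC=C(C)C)CCC(=O)CC(OC)=C(C(=O)OC)C(=O)/C=C/c1ccc(OCOC)cc1OCOC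
F2 | step 9 | (2R,2''R)-2',4'-di-O-MOM-kurarinone (C2 epimer of 21) | C=C(C)[C@H](CC=C(C)C)Cc1c(O)cc(OC)c2c1O[C@@H](c1ccc(OCOC)cc1OCOC)CC2=O
F3 | step 9 | (2R,4R)-cis-flavan-4-ol derived from F2 | C=C(C)[C@H](CC=C(C)C)Cc1c(O)cc(OC)c2c1O[C@@H](c1ccc(OCOC)cc1OCOC)C[C@H]2O
F4 | step 7 | triacetic acid lactone, 4-hydroxy-6-methyl-2H-pyran-2-one | CC1=CC(O)=CC(=O)O1
F5 | step 7 | 4-hydroxy-6-[(3S)-6-methyl-3-(prop-1-en-2-yl)hept-5-en-1-yl]-2H-pyran-2-one | C=C(C)[C@H](CC=C(C)C)CCC1=CC(O)=CC(=O)O1
F6 | step 7 | 3-acetyl-4-hydroxy-6-[(3S)-6-methyl-3-(prop-1-en-2-yl)hept-5-en-1-yl]-2H-pyran-2-one | C=C(C)[C@H](CC=C(C)C)CCC1=CC(O)=C(C(C)=O)C(=O)O1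
F7 | step 8 | 3-{(2E)-3-[2,4-bis(methoxymethoxy)phenyl]prop-2-enoyl}-6-[(3S)-6-methyl-3-(prop-1-en-2-yl)hept-5-en-1-yl]-2-oxo-2H-pyran-4-yl 4-methylbenzenesulfonate | C=C(C)[C@H](CC=C(C)C)CCC1=CC(OS(=O)(=O)c2ccc(C)cc2)=C(C(=O)/C=C/c2ccc(OCOC)cc2OCOC)C(=O)O1
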